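**Plan**

1. Retrosynthesis: first cut the side-chain ester C–O bond (to 3-methylbut-2-enoic acid). Then cut the whole quinone ring at C1–C2, C3–C4 and C4–C4a (to a carbene carbon on C8a, acetylene and one CO). Last, cut the side chain at C1'–C2' and at its C3'=C4' double bond (to an aryl aldehyde, an allyl donor and 2-methyl-2-butene).
2. Forward: 2,5-dihydroxybenzaldehyde becomes the fully substituted benzenoid ring (O5 silylated, side chain on C7, OMe on C8, Br on C8a). The quinone ring arises last, in one operation, from a chromium carbene on C8a, acetylene and CO, and closes by bond formation between the CO-derived C4 and the arene carbon C4a.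
3. Enabling feature: C1 and C4 of the quinone ring carry para oxygens and C2/C3 are bare CH, which is the imprint of carbene carbon + HC≡CH + CO. In the benzenoid ring C8a has one hydrogen-bearing ortho neighbour only, C4a (C8 holds OMe), so the ketene carbon can close nowhere else.
4. The annulation leaves O4 as a free phenol while O5 and O8 are capped, so oxidation puts the quinone in the new ring. The helpers (Cr(CO)5, the methyl on O1, two silyl groups) leave in steps 8 and 9.
5. Stereochemistry: the single (R) carbinol centre comes from a catalytic asymmetric allylation of the aldehyde and is carried through unchanged; the ester is made without breaking the C1'–O bond.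

Key step: step 8

Remark: naphthalene locants follow the numbering of the plan (C1–C4 quinone ring, C4a/C8a ring fusion, C5 hydroxyl, C7 side chain, C8 methoxy; side-chain carbons primed). In the SMILES of the chromium compounds the five CO ligands are written as separate components.

**Route**

Step 1
Reactants: 1 2,5-dihydroxybenzaldehyde
Product: 2 2-hydroxy-5-(triisopropylsilyloxy)benzaldehyde
Conditions: TIPSCl, imidazole, DMF, 0 °C to rt
Reagents that add atoms: triisopropylsilyl chloride (TIPSCl), CC(C)[Si](Cl)(C(C)C)C(C)C
Why: Regioselective O-silylation; the C2 hydroxyl is hydrogen-bonded to and flanked by the formyl group, so the bulky chlorosilane should react only at the free C5 hydroxyl.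

Step 2
Reactants: 2 2-hydroxy-5-(triisopropylsilyloxy)benzaldehyde
Product: 3 3-bromo-2-hydroxy-5-(triisopropylsilyloxy)benzaldehyde
Conditions: NBS, MeCN, 0 °C
Reagents that add atoms: N-bromosuccinimide (NBS), O=C1CCC(=O)N1Br
Why: Electrophilic aromatic bromination; the free phenol activates one open position only, C3 (its para carbon carries the silyloxy group, its other ortho carbon the formyl group), and the positions next to the bulky silyl ether are less activated and shielded.

Step 3
Reactants: 3 3-bromo-2-hydroxy-5-(triisopropylsilyloxy)benzaldehyde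
Product: 4 3-bromo-2-methoxy-5-(triisopropylsilyloxy)benzaldehyde
Conditions: MeI, K2CO3, acetone, 50 °C
Reagents that add atoms: iodomethane (MeI), CI
Why: Williamson ether synthesis on the phenoxide; the triisopropylsilyl aryl ether should tolerate K2CO3 in an aprotic solvent.

Step 4
Reactants: 4 3-bromo-2-methoxy-5-(triisopropylsilyloxy)benzaldehyde; 5 allyltributylstannane
Product: 6 (1R)-1-[3-bromo-2-methoxy-5-(triisopropylsilyloxy)phenyl]but-3-en-1-ol
Conditions: (R)-BINOL (20 mol %), Ti(OiPr)4 (10 mol %), 4 Å MS, CH2Cl2, −20 °C; aq NaHCO3 work-up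
Reagents that add atoms: none
Why: Keck asymmetric allylation; the (R)-BINOL-derived titanium Lewis acid is expected to deliver the allyl group to the re face of the aryl aldehyde, which gives the (R) carbinol (O > aryl > allyl), the sense known for aromatic aldehydes.

Step 5
Reactants: 6 (1R)-1-[3-bromo-2-methoxy-5-(triisopropylsilyloxy)phenyl]but-3-en-1-ol; 7 2-methyl-2-butene
Product: 8 (1R)-1-[3-bromo-2-methoxy-5-(triisopropylsilyloxy)phenyl]-4-methylpent-3-en-1-ol
Conditions: second-generation Grubbs catalyst (H2IMes)(PCy3)Cl2Ru=CHPh (5 mol %), 2-methyl-2-butene/CH2Cl2, 40 °C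
Reagents that add atoms: none
Why: Olefin cross-metathesis; the terminal alkene exchanges its methylene for the isopropylidene unit of the excess trisubstituted alkene with loss of propene, and the carbinol centre is not involved.

Step 6
Reactants: 8 (1R)-1-[3-bromo-2-methoxy-5-(triisopropylsilyloxy)phenyl]-4-methylpent-3-en-1-ol
Product: 9 {3-bromo-5-[(1R)-1-(tert-butyldimethylsilyloxy)-4-methylpent-3-enyl]-4-methoxyphenoxy}triisopropylsilane
Conditions: TBSCl, imidazole, DMF, rt
Reagents that add atoms: tert-butyldimethylsilyl chloride (TBSCl), CC(C)(C)[Si](C)(C)Cl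
Why: Silyl ether formation at the secondary alcohol, which masks the only acidic proton before the organolithium step; the configuration is untouched because the C–O bond is not broken.

Step 7
Reactants: 9 {3-bromo-5-[(1R)-1-(tert-butyldimethylsilyloxy)-4-methylpent-3-enyl]-4-methoxyphenoxy}triisopropylsilane
Product: 12 pentacarbonyl[aryl(methoxy)methylidene]chromium carbene complex, via aryllithium 10 (not isolated), via lithium acylchromate 11 (not isolated)
Conditions: n-BuLi, Et2O, −78 °C; Cr(CO)6, −78 °C to rt; then Me3OBF4, CH2Cl2, 0 °C to rt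
Reagents that add atoms: hexacarbonylchromium Cr(CO)6, [Cr].[C-]#[O+].[C-]#[O+].[C-]#[O+].[C-]#[O+].[C-]#[O+].[C-]#[O+]; trimethyloxonium tetrafluoroborate Me3OBF4, C[O+](C)C.F[B-](F)(F)F
Why: Fischer carbene synthesis; bromine–lithium exchange at C8a, addition of the aryllithium to a CO ligand and O-methylation of the acyl chromate with Meerwein's salt should give the zerovalent chromium carbene, the silyl ethers and the remote alkene being inert to each stage.

Step 8
Reactants: 12 pentacarbonyl[aryl(methoxy)methylidene]chromium carbene complex; 13 acetylene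
Product: 15 7-[(1R)-1-(tert-butyldimethylsilyloxy)-4-methylpent-3-enyl]-8-methoxy-5-(triisopropylsilyloxy)naphthalene-1,4-dione, via methoxynaphthol 14 (not isolated)
Conditions: acetylene (1 atm), THF, 50 °C; then (NH4)2Ce(NO3)6, MeCN/H2O, 0 °C
Reagents that add atoms: water, O
Why: Thermal loss of one CO from 12 (eased by the ortho methoxy group, which can occupy the vacant site) lets acetylene bind and insert into the Cr=C bond, CO insertion into the resulting vinylcarbene gives a chromium-bound dienylketene Ar–C(OMe)=CH–CH=C=O, its ketene carbon (C4) closes onto the arene carbon C4a in a 6π electrocyclization, and tautomerization of the cyclohexadienone gives the chromium-bound 4-methoxy-1-naphthol 14. This is the Dötz benzannulation, a three-component union of carbene carbon, alkyne and a CO ligand, followed by the customary oxidative work-up with tetravalent cerium, which strips the metal and turns the p-methoxynaphthol into the quinone with loss of methanol (the C1 oxygen of 15 then comes from water, the C4 oxygen from CO). The quinone ring closes in the six-membered, all-sp2 electrocyclic mode, a disrotatory hexatriene-to-cyclohexadiene closure in which the arene bond C8a–C4a is one terminal double bond, so no Baldwin-type constraint applies. No stereocenter is formed, and the (R) carbinol centre is remote and untouched. Three selectivities are needed: the closure site is fixed because C8 is blocked by OMe and only C4a bears hydrogen, alkyne regiochemistry cannot arise because acetylene is symmetrical, and CO insertion (phenol formation) over cyclopentannulation is favoured by chromium, an alkoxy carbene and THF. The oxidation should fall on the new ring alone because it holds the only free phenol, the benzenoid ring being capped as methyl and triisopropylsilyl ethers.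

Step 9
Reactants: 15 7-[(1R)-1-(tert-butyldimethylsilyloxy)-4-methylpent-3-enyl]-8-methoxy-5-(triisopropylsilyloxy)naphthalene-1,4-dione
Product: 16 5-hydroxy-7-[(1R)-1-hydroxy-4-methylpent-3-enyl]-8-methoxynaphthalene-1,4-dione
Conditions: Bu4NF, AcOH (1:1), THF, 0 °C to rt
Reagents that add atoms: none
Why: Fluoride-mediated desilylation of both silyl ethers, buffered with acetic acid so that the base-sensitive quinone and the acid-sensitive carbinol/prenyl pair are both spared.

Step 10
Reactants: 16 5-hydroxy-7-[(1R)-1-hydroxy-4-methylpent-3-enyl]-8-methoxynaphthalene-1,4-dione; 17 3-methylbut-2-enoic acid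
Product: 18 (1R)-1-(4-hydroxy-1-methoxy-5,8-dioxo-5,8-dihydronaphthalen-2-yl)-4-methylpent-3-enyl 3-methylbut-2-enoate (CNP0130192.1)
Conditions: DCC, DMAP (cat.), CH2Cl2, 0 °C to rt
Reagents that add atoms: none
Why: Steglich esterification; the secondary alcohol should be acylated while the C5 phenol, locked in a hydrogen bond to the C4 carbonyl, stays free, as is typical of peri-hydroxyquinone carbinols, and the configuration is retained because the C1'–O bond is not broken.

**Compound list**

1 | 2,5-dihydroxybenzaldehyde | Oc1ccc(O)cc1C=O | starting material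
2 | 2-hydroxy-5-(triisopropylsilyloxy)benzaldehyde | Oc1ccc(O[Si](C(C)C)(C(C)C)C(C)C)cc1C=O | intermediate
3 | 3-bromo-2-hydroxy-5-(triisopropylsilyloxy)benzaldehyde | Oc1c(C=O)cc(O[Si](C(C)C)(C(C)C)C(C)C)cc1Br | intermediate
4 | 3-bromo-2-methoxy-5-(triisopropylsilyloxy)benzaldehyde | COc1c(C=O)cc(O[Si](C(C)C)(C(C)C)C(C)C)cc1Br | intermediate
5 | allyltributylstannane | C=CC[Sn](CCCC)(CCCC)CCCC | starting material
6 | (1R)-1-[3-bromo-2-methoxy-5-(triisopropylsilyloxy)phenyl]but-3-en-1-ol | COc1c([C@@H](CC=C)O)cc(O[Si](C(C)C)(C(C)C)C(C)C)cc1Br | intermediate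
7 | 2-methyl-2-butene | CC=C(C)C | starting material
8 | (1R)-1-[3-bromo-2-methoxy-5-(triisopropylsilyloxy)phenyl]-4-methylpent-3-en-1-ol | COc1c([C@@H](CC=C(C)C)O)cc(O[Si](C(C)C)(C(C)C)C(C)C)cc1Br | intermediate
9 | {3-bromo-5-[(1R)-1-(tert-butyldimethylsilyloxy)-4-methylpent-3-enyl]-4-methoxyphenoxy}triisopropylsilane | COc1c([C@@H](CC=C(C)C)O[Si](C)(C)C(C)(C)C)cc(O[Si](C(C)C)(C(C)C)C(C)C)cc1Br | intermediate
10 | {3-[(1R)-1-(tert-butyldimethylsilyloxy)-4-methylpent-3-enyl]-2-methoxy-5-(triisopropylsilyloxy)phenyl}lithium | COc1c([C@@H](CC=C(C)C)O[Si](C)(C)C(C)(C)C)cc(O[Si](C(C)C)(C(C)C)C(C)C)cc1[Li] | intermediate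
11 | lithium pentacarbonyl{3-[(1R)-1-(tert-butyldimethylsilyloxy)-4-methylpent-3-enyl]-2-methoxy-5-(triisopropylsilyloxy)benzoyl}chromate (acyl chromate) | COc1c([C@@H](CC=C(C)C)O[Si](C)(C)C(C)(C)C)cc(O[Si](C(C)C)(C(C)C)C(C)C)cc1C([O-])=[Cr].[Li+].[C-]#[O+].[C-]#[O+].[C-]#[O+].[C-]#[O+].[C-]#[O+] | intermediate
12 | pentacarbonyl{[3-[(1R)-1-(tert-butyldimethylsilyloxy)-4-methylpent-3-enyl]-2-methoxy-5-(triisopropylsilyloxy)phenyl](methoxy)methylidene}chromium (zerovalent chromium Fischer carbene) | COc1c([C@@H](CC=C(C)C)O[Si](C)(C)C(C)(C)C)cc(O[Si](C(C)C)(C(C)C)C(C)C)cc1C(OC)=[Cr].[C-]#[O+].[C-]#[O+].[C-]#[O+].[C-]#[O+].[C-]#[O+] | intermediate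
13 | acetylene (ethyne) | C#C | starting material
14 | 6-[(1R)-1-(tert-butyldimethylsilyloxy)-4-methylpent-3-enyl]-4,5-dimethoxy-8-(triisopropylsilyloxy)naphthalen-1-ol (formed as its Cr(CO)3 complex; hydroxyl on C4 and methoxy on C1 in plan numbering) | COc1c([C@@H](CC=C(C)C)O[Si](C)(C)C(C)(C)C)cc(O[Si](C(C)C)(C(C)C)C(C)C)c2c(O)ccc(OC)c12 | intermediate
15 | 7-[(1R)-1-(tert-butyldimethylsilyloxy)-4-methylpent-3-enyl]-8-methoxy-5-(triisopropylsilyloxy)naphthalene-1,4-dione | COc1c([C@@H](CC=C(C)C)O[Si](C)(C)C(C)(C)C)cc(O[Si](C(C)C)(C(C)C)C(C)C)c2c1C(=O)C=CC2=O | intermediate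
16 | 5-hydroxy-7-[(1R)-1-hydroxy-4-methylpent-3-enyl]-8-methoxynaphthalene-1,4-dione | COc1c([C@@H](CC=C(C)C)O)cc(O)c2c1C(=O)C=CC2=O | intermediate
17 | 3-methylbut-2-enoic acid | CC(C)=CC(=O)O | starting material
18 | (1R)-1-(4-hydroxy-1-methoxy-5,8-dioxo-5,8-dihydronaphthalen-2-yl)-4-methylpent-3-enyl 3-methylbut-2-enoate (CNP0130192.1) | COc1c([C@@H](CC=C(C)C)OC(=O)C=C(C)C)cc(O)c2c1C(=O)C=CC2=O | target

**Step count and risks**

Total step count: 10. Longest linear sequence: 10 steps (from 1 to 18).

Steps most likely to fail:

Step 8. Acetylene may insert repeatedly into the carbene (oligomerization), the vinylcarbene may divert to cyclopentannulation, or the cerium work-up may over-oxidize or desilylate. The fallback sets out from 9 and comes back at 15, and builds the quinone ring by a cycloaddition instead of the carbene union. Treatment of 9 with LDA in THF in the presence of excess furan (−78 °C to rt) should remove the hydrogen on C4a, eliminate bromide and trap the C4a–C8a aryne as the [4+2] adduct, the 1,4-epoxy-1,4-dihydronaphthalene F1 (both bridge diastereomers). Catalytic camphorsulfonic acid in CH2Cl2 (0 °C) should open the oxygen bridge to the two regioisomeric naphthols, the 4-naphthol F2 and the 1-naphthol F3. Both should converge on 15 when the free para position is oxidized with Fremy's salt, (KSO3)2NO, in buffered aqueous acetone.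

Step 10. Acylation may also occur at the C5 phenol, or the unsaturated acid may give N-acylurea or deconjugated ester. The fallback sets out from 15 and comes back at 18, and changes the order of deprotection so that the phenol stays capped during acylation. HF·pyridine in THF/pyridine (0 °C) should cleave the alkyl tert-butyldimethylsilyl ether selectively and give the phenol-protected carbinol F4. Steglich esterification with 17 (DCC, DMAP, CH2Cl2) should then give the phenol-protected ester F5. Buffered Bu4NF/AcOH in THF (0 °C) removes the aryl triisopropylsilyl group to give 18.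

Step 4. Facial selectivity may be poor, or turnover slow, because the ortho methoxy group can chelate titanium. The fallback sets out from 8 (material of insufficient enantiomeric purity) and comes back at 8, and replaces catalyst-controlled C–C bond formation by reagent-controlled ketone reduction. Oxidation with Dess–Martin periodinane (NaHCO3, CH2Cl2, 0 °C) should give the aryl ketone F6. Corey–Bakshi–Shibata reduction with catecholborane and catalytic (S)-2-methyl-CBS-oxazaborolidine (toluene, −78 °C) should return (R)-8, the aryl group acting as the large substituent. Catecholborane is chosen because it should not hydroborate the trisubstituted alkene.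

**Further compounds**

F1 | step 8 | 7-[(1R)-1-(tert-butyldimethylsilyloxy)-4-methylpent-3-enyl]-8-methoxy-5-(triisopropylsilyloxy)-1,4-dihydro-1,4-epoxynaphthalene (both bridge diastereomers) | COc1c([C@@H](CC=C(C)C)O[Si](C)(C)C(C)(C)C)cc(O[Si](C(C)C)(C(C)C)C(C)C)c2c1C1OC2C=C1
F2 | step 8 | 6-[(1R)-1-(tert-butyldimethylsilyloxy)-4-methylpent-3-enyl]-5-methoxy-8-(triisopropylsilyloxy)naphthalen-1-ol (hydroxyl on C4 in plan numbering) | COc1c([C@@H](CC=C(C)C)O[Si](C)(C)C(C)(C)C)cc(O[Si](C(C)C)(C(C)C)C(C)C)c2c(O)cccc12
F3 | step 8 | 7-[(1R)-1-(tert-butyldimethylsilyloxy)-4-methylpent-3-enyl]-8-methoxy-5-(triisopropylsilyloxy)naphthalen-1-ol (hydroxyl on C1 in plan numbering) | COc1c([C@@H](CC=C(C)C)O[Si](C)(C)C(C)(C)C)cc(O[Si](C(C)C)(C(C)C)C(C)C)c2cccc(O)c12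
F4 | step 10 | 7-[(1R)-1-hydroxy-4-methylpent-3-enyl]-8-methoxy-5-(triisopropylsilyloxy)naphthalene-1,4-dione | COc1c([C@@H](CC=C(C)C)O)cc(O[Si](C(C)C)(C(C)C)C(C)C)c2c1C(=O)C=CC2=O
F5 | step 10 | (1R)-1-[1-methoxy-5,8-dioxo-4-(triisopropylsilyloxy)-5,8-dihydronaphthalen-2-yl]-4-methylpent-3-enyl 3-methylbut-2-enoate | COc1c([C@@H](CC=C(C)C)OC(=O)C=C(C)C)cc(O[Si](C(C)C)(C(C)C)C(C)C)c2c1C(=O)C=CC2=O
F6 | step 4 | 1-[3-bromo-2-methoxy-5-(triisopropylsilyloxy)phenyl]-4-methylpent-3-en-1-one | COc1c(C(=O)CC=C(C)C)cc(O[Si](C(C)C)(C(C)C)C(C)C)cc1Br
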